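The synthesis rests on making the ring-fusion bond of the cis-bicyclo[3.3.0]octene (rings A and B), the bond between the methyl-bearing quaternary carbon and the allylic ring-fusion CH, by a gold-catalysed enyne cyclisation/semipinacol cascade. The step exploits that this quaternary carbon with its methyl and ring-B CH2 is a latent isopropenyl group, that the ring-B alkene is a latent alkyne and that the neighbouring ring-A carbon can be a ketone. The precursor is a cis-1-isopropenyl-2-alkynylcyclobutanol whose alkyne already carries the hydroazulene (rings C and D); one operation expands the cyclobutane to ring A, closes ring B and sets the quaternary centre. The ketone then anchors the side chain.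

Key step: step 19

Remark: 1 is taken as the commercial enantiopure statin side-chain aldehyde; the ring-D carbinol that carries the triethylsilyl group is oxidised in step 27, so its configuration only serves to direct step 3 (ring labels: A side-chain-bearing cyclopentane, B cyclopentene, C cyclopentane fused to the seven-membered ring D).

Step 1
Reactants: 1 tert-butyl 2-[(4R,6S)-6-formyl-2,2-dimethyl-1,3-dioxan-4-yl]acetate
Product: 2 tert-butyl 2-[(4R,6S)-6-ethenyl-2,2-dimethyl-1,3-dioxan-4-yl]acetate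
Conditions: Ph3PCH3Br, KN(SiMe3)2, THF, −78 °C to 0 °C
Reagents that add atoms: methyltriphenylphosphonium bromide, C[P+](c1ccccc1)(c1ccccc1)c1ccccc1.[Br-]
Why: Wittig methylenation of the α-alkoxy aldehyde at low temperature should give the vinyl group, which later supplies two ring-D carbons, without touching the two existing stereocentres.

Step 2
Reactants: 2 tert-butyl 2-[(4R,6S)-6-ethenyl-2,2-dimethyl-1,3-dioxan-4-yl]acetate
Product: 3 (4R,6S)-6-ethenyl-4-hydroxyoxan-2-one
Conditions: CF3CO2H, CH2Cl2, 0 °C to rt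
Reagents that add atoms: none
Why: Acid cleavage of the acetonide and the tert-butyl ester followed by δ-lactonisation ties one carbinol oxygen into the ring and leaves the other free, so the two oxygens of the syn-1,3-diol become distinguishable.

Step 3
Reactants: 3 (4R,6S)-6-ethenyl-4-hydroxyoxan-2-one, 4 methyl 4-iodobutanoate
Product: 5 methyl 4-[(3S,4R,6S)-6-ethenyl-4-hydroxy-2-oxooxan-3-yl]butanoate
Conditions: LiN(iPr)2 (2.2 equiv), THF, −78 °C; then 4, DMPU, −78 °C to −40 °C
Reagents that add atoms: none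
Why: Alkylation of the dianion of the β-hydroxy lactone (Fráter–Seebach-type enolate alkylation) should occur trans to the neighbouring alkoxide on the six-membered ring, which sets the future C/D ring-fusion methine relative to the existing carbinol centres.

Step 4
Reactants: 5 methyl 4-[(3S,4R,6S)-6-ethenyl-4-hydroxy-2-oxooxan-3-yl]butanoate
Product: 6 methyl 4-[(3S,4R,6S)-6-ethenyl-2-oxo-4-(triethylsilyloxy)oxan-3-yl]butanoate
Conditions: Et3SiCl, imidazole, DMF, 0 °C
Reagents that add atoms: chlorotriethylsilane, CC[Si](Cl)(CC)CC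
Why: Standard silylation of the only free alcohol gives the triethylsilyl ether that is removed selectively before the late oxidation to the ring-D ketone.

Step 5
Reactants: 6 methyl 4-[(3S,4R,6S)-6-ethenyl-2-oxo-4-(triethylsilyloxy)oxan-3-yl]butanoate
Product: 7 methyl (3S)-3-[(1R,3S)-3-hydroxy-1-(triethylsilyloxy)pent-4-en-1-yl]-2-oxocyclopentane-1-carboxylate
Conditions: LiN(iPr)2 (2.1 equiv), THF, −78 °C to −30 °C; then AcOH
Reagents that add atoms: none
Why: Kinetic deprotonation of the unhindered ester CH2 and intramolecular Claisen (Dieckmann-type) acylation by the lactone carbonyl should close ring C as the enolisable β-keto ester and release the second carbinol as its alkoxide, leaving the existing stereocentres untouched.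

Step 6
Reactants: 7 methyl (3S)-3-[(1R,3S)-3-hydroxy-1-(triethylsilyloxy)pent-4-en-1-yl]-2-oxocyclopentane-1-carboxylate
Product: 8 methyl (3S)-3-[(1R,3S)-3-(tert-butyldimethylsilyloxy)-1-(triethylsilyloxy)pent-4-en-1-yl]-2-oxocyclopentane-1-carboxylate
Conditions: t-BuMe2SiCl, imidazole, DMF, rt
Reagents that add atoms: tert-butylchlorodimethylsilane, CC(C)(C)[Si](C)(C)Cl
Why: Standard silylation of the liberated allylic alcohol with the more robust silyl group completes the differentiation of the two carbinols.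

Step 7
Reactants: 8 methyl (3S)-3-[(1R,3S)-3-(tert-butyldimethylsilyloxy)-1-(triethylsilyloxy)pent-4-en-1-yl]-2-oxocyclopentane-1-carboxylate
Product: 9 methyl (3S)-3-[(1R,3S)-3-(tert-butyldimethylsilyloxy)-1-(triethylsilyloxy)pent-4-en-1-yl]-2-(trifluoromethylsulfonyloxy)cyclopent-1-ene-1-carboxylate
Conditions: NaH, PhNTf2, THF, 0 °C to rt
Reagents that add atoms: N-phenylbis(trifluoromethanesulfonimide), O=S(=O)(N(c1ccccc1)S(=O)(=O)C(F)(F)F)C(F)(F)F
Why: O-Sulfonylation of the β-keto ester enolate (enol triflate formation) fixes the double bond between the ester-bearing carbon and the future ring-fusion carbon and provides the electrophile for ring closure.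

Step 8
Reactants: 9 methyl (3S)-3-[(1R,3S)-3-(tert-butyldimethylsilyloxy)-1-(triethylsilyloxy)pent-4-en-1-yl]-2-(trifluoromethylsulfonyloxy)cyclopent-1-ene-1-carboxylate
Product: 11 methyl (3aR,4R,6R)-6-(tert-butyldimethylsilyloxy)-4-(triethylsilyloxy)-2,3,3a,4,5,6,7,8-octahydroazulene-1-carboxylate, via alkylborane 10 (not isolated)
Conditions: 9-BBN, THF, rt; then PdCl2(dppf), AsPh3, Cs2CO3, DMF/H2O, 60 °C, high dilution
Reagents that add atoms: none
Why: Anti-Markovnikov hydroboration of the terminal vinyl group and intramolecular B-alkyl Suzuki–Miyaura coupling with the activated enol triflate should close the seven-membered ring D without forming or touching a stereocentre.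

Step 9
Reactants: 11 methyl (3aR,4R,6R)-6-(tert-butyldimethylsilyloxy)-4-(triethylsilyloxy)-2,3,3a,4,5,6,7,8-octahydroazulene-1-carboxylate
Product: 13 methyl (1S,3aR,4R,6R)-6-(tert-butyldimethylsilyloxy)-4-(triethylsilyloxy)-1,2,3,3a,4,5,6,7-octahydroazulene-1-carboxylate, via lithium dienolate 12 (not isolated)
Conditions: LiN(iPr)2, DMPU, THF, −78 °C; then AcOH, −78 °C
Reagents that add atoms: none
Why: In this deconjugative protonation the base removes the γ-hydrogen of the ring-D CH2 that lies cis to the ester, and kinetic α-protonation of the dienolate from the face opposite to the silyloxy-bearing carbon at the ring fusion should place the new hydrogen cis to the ring-fusion hydrogen while moving the double bond into ring D.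

Step 10
Reactants: 13 methyl (1S,3aR,4R,6R)-6-(tert-butyldimethylsilyloxy)-4-(triethylsilyloxy)-1,2,3,3a,4,5,6,7-octahydroazulene-1-carboxylate
Product: 14 (1S,3aR,4R,6R)-6-(tert-butyldimethylsilyloxy)-4-(triethylsilyloxy)-1,2,3,3a,4,5,6,7-octahydroazulene-1-carbaldehyde
Conditions: iBu2AlH (1.1 equiv), CH2Cl2, −78 °C
Reagents that add atoms: none
Why: Low-temperature partial reduction of the methyl ester (hydride reduction through the stable tetrahedral aluminate) should stop at the aldehyde without moving the β,γ-double bond or epimerising the α-centre.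

Step 11
Reactants: 14 (1S,3aR,4R,6R)-6-(tert-butyldimethylsilyloxy)-4-(triethylsilyloxy)-1,2,3,3a,4,5,6,7-octahydroazulene-1-carbaldehyde
Product: 15 (1R,3aR,4R,6R)-6-(tert-butyldimethylsilyloxy)-1-ethynyl-4-(triethylsilyloxy)-1,2,3,3a,4,5,6,7-octahydroazulene (its bicyclic unit, attached through C-1 with unchanged configuration, is called Az below)
Conditions: Me3SiCHN2, n-BuLi, THF, −78 °C; then 14, −78 °C to 0 °C
Reagents that add atoms: trimethylsilyldiazomethane, C[Si](C)(C)C=[N+]=[N-]
Why: Colvin homologation (addition of lithiated trimethylsilyldiazomethane, Peterson-type elimination and 1,2-hydride shift of the alkylidene carbene) converts the aldehyde into the terminal alkyne under cold, non-equilibrating conditions that keep the adjacent stereocentre.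

Step 12
Reactants: 16 1-cyclobutylethan-1-one
Product: 17 1-(1-bromocyclobutyl)ethan-1-one
Conditions: Br2, cat. HBr, CH2Cl2, 0 °C
Reagents that add atoms: bromine, BrBr
Why: Acid-catalysed α-bromination of the ketone proceeds through the more substituted enol and therefore places bromine on the ring carbon.

Step 13
Reactants: 17 1-(1-bromocyclobutyl)ethan-1-one
Product: 18 1-(cyclobut-1-en-1-yl)ethan-1-one
Conditions: Li2CO3, LiBr, DMF, 110 °C
Reagents that add atoms: none
Why: Dehydrobromination of the tertiary α-bromo ketone (base-mediated elimination) can only use ring hydrogens and gives the conjugated cyclobutenyl ketone.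

Step 14
Reactants: 18 1-(cyclobut-1-en-1-yl)ethan-1-one
Product: 19 (1S)-1-(cyclobut-1-en-1-yl)ethan-1-ol
Conditions: (R)-2-methyl-CBS-oxazaborolidine (10 mol %), BH3·SMe2, THF, −40 °C
Reagents that add atoms: none
Why: Corey–Bakshi–Shibata reduction of the enone, with the alkenyl group as the large substituent, should give the (S)-allylic alcohol by reagent control.

Step 15
Reactants: 19 (1S)-1-(cyclobut-1-en-1-yl)ethan-1-ol
Product: 20 (1S)-1-[(1S,4S)-5-oxabicyclo[2.1.0]pentan-1-yl]ethan-1-ol
Conditions: VO(acac)2 (2 mol %), t-BuOOH, CH2Cl2, 0 °C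
Reagents that add atoms: tert-butyl hydroperoxide, CC(C)(C)OO
Why: Vanadium-catalysed hydroxyl-directed epoxidation of a secondary allylic alcohol with a geminal ring substituent is erythro-selective (allylic 1,2-strain model), so the carbinol configuration fixes the face of the epoxide and both epoxide carbons.

Step 16
Reactants: 15 (1R,3aR,4R,6R)-6-(tert-butyldimethylsilyloxy)-1-ethynyl-4-(triethylsilyloxy)-1,2,3,3a,4,5,6,7-octahydroazulene, 20 (1S)-1-[(1S,4S)-5-oxabicyclo[2.1.0]pentan-1-yl]ethan-1-ol
Product: 22 (1R,2S)-2-(Az-ethynyl)-1-[(1S)-1-hydroxyethyl]cyclobutan-1-ol, via alkynylalane 21 (not isolated)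
Conditions: 15, n-BuLi, toluene, 0 °C; Et2AlCl; then 20 (as its lithium alkoxide, n-BuLi), 0 °C to rt
Reagents that add atoms: none
Why: Hydroxyl-assisted opening of the 2,3-epoxy alcohol by the alkynylalane occurs at the less substituted epoxide carbon with inversion (SN2 epoxide opening), which places the alkyne trans to the tertiary hydroxyl, cis to the future isopropenyl group, and fixes the stereocentre that becomes the A/B ring-fusion methine.

Step 17
Reactants: 22 (1R,2S)-2-(Az-ethynyl)-1-[(1S)-1-hydroxyethyl]cyclobutan-1-ol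
Product: 23 1-[(1R,2S)-2-(Az-ethynyl)-1-hydroxycyclobutyl]ethan-1-one
Conditions: Dess–Martin periodinane, NaHCO3, CH2Cl2, 0 °C
Reagents that add atoms: none
Why: Dess–Martin oxidation converts the secondary carbinol into the methyl ketone and cannot oxidise the tertiary alcohol.

Step 18
Reactants: 23 1-[(1R,2S)-2-(Az-ethynyl)-1-hydroxycyclobutyl]ethan-1-one
Product: 24 (1R,2S)-2-(Az-ethynyl)-1-(prop-1-en-2-yl)cyclobutan-1-ol
Conditions: Ph3PCH3Br, KN(SiMe3)2 (3 equiv of ylide), THF, −78 °C to 0 °C
Reagents that add atoms: methyltriphenylphosphonium bromide, C[P+](c1ccccc1)(c1ccccc1)c1ccccc1.[Br-]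
Why: Wittig methylenation of the α-hydroxy methyl ketone with excess ylide installs the isopropenyl group and thereby completes the 3-hydroxy-1,5-enyne needed for the cascade.

Step 19
Reactants: 24 (1R,2S)-2-(Az-ethynyl)-1-(prop-1-en-2-yl)cyclobutan-1-ol
Product: 25 (3aS,6aR)-5-Az-6a-methyl-3,3a,6,6a-tetrahydropentalen-1(2H)-one
Conditions: Ph3PAuCl (5 mol %), AgSbF6 (5 mol %), CH2Cl2, rt
Reagents that add atoms: none
Why: The cationic gold phosphine complex activates the alkyne of the 3-hydroxy-1,5-enyne, the isopropenyl CH2 attacks the distal alkyne carbon in a 6-endo-dig carbocyclisation, and the tertiary cation that results next to the carbinol is quenched by a pinacol-type 1,2-shift of the alkynyl-bearing cyclobutane carbon, after which protodeauration by the released proton frees the catalyst. The closest known reaction types are the gold-catalysed cyclisation/pinacol cascade of 3-silyloxy-1,5-enynes and the gold-promoted semipinacol ring expansion of cyclobutanols. Ring B closes by the 6-endo-dig attack and the ensuing contraction of the six-membered ring, and ring A closes by one-carbon expansion of the cyclobutane, both through the single 1,2-shift that creates the ring-fusion bond. The migrating methine keeps its configuration, and the new quaternary centre is dictated by it because two five-membered rings sharing this bond can only be cis-fused, so both centres trace back to the epoxide of step 15. The step needs the substituted ring carbon to migrate in preference to the cyclobutane CH2 and needs the isopropenyl and alkynyl groups cis on the four-membered ring; the first is secured by the higher migratory aptitude of the secondary carbon that is allylic to the vinylgold unit, the second by the anti epoxide opening of step 16.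

Step 20
Reactants: 25 (3aS,6aR)-5-Az-6a-methyl-3,3a,6,6a-tetrahydropentalen-1(2H)-one
Product: 26 (3aS,6aR)-5-Az-6a-methyl-3,3a,6,6a-tetrahydropentalen-1-yl trifluoromethanesulfonate
Conditions: KN(SiMe3)2, PhNTf2, THF, −78 °C
Reagents that add atoms: N-phenylbis(trifluoromethanesulfonimide), O=S(=O)(N(c1ccccc1)S(=O)(=O)C(F)(F)F)C(F)(F)F
Why: Deprotonation can only occur at the single α-CH2 of the ketone, and O-sulfonylation of the enolate gives the enol triflate (standard vinyl triflate formation).

Step 21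
Reactants: 26 (3aS,6aR)-5-Az-6a-methyl-3,3a,6,6a-tetrahydropentalen-1-yl trifluoromethanesulfonate
Product: 28 1-[(3aS,6aR)-5-Az-6a-methyl-3,3a,6,6a-tetrahydropentalen-1-yl]ethan-1-one, via ethoxydiene 27 (not isolated)
Conditions: Pd(PPh3)4 (5 mol %), LiCl, tributyl(1-ethoxyvinyl)stannane, THF, 65 °C; then aq. oxalic acid, 0 °C
Reagents that add atoms: tributyl(1-ethoxyvinyl)stannane, CCCC[Sn](CCCC)(CCCC)C(=C)OCC; water, O
Why: Stille coupling of the hindered vinyl triflate with the ethoxyvinylstannane, a reaction well established for neopentyl cyclopentenyl triflates, followed by mild hydrolysis of the enol ether gives the conjugated methyl ketone.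

Step 22
Reactants: 28 1-[(3aS,6aR)-5-Az-6a-methyl-3,3a,6,6a-tetrahydropentalen-1-yl]ethan-1-one
Product: 29 1-[(1S,3aS,6aR)-5-Az-6a-methyl-1,2,3,3a,6,6a-hexahydropentalen-1-yl]ethan-1-one
Conditions: [(Ph3P)CuH]6, toluene, H2O (2 equiv), rt
Reagents that add atoms: none
Why: Chemoselective conjugate reduction of the enone by the copper hydride cluster leaves the isolated trisubstituted alkenes untouched, and kinetic protonation of the enolate from the convex face of the cis-fused diquinane should place the acetyl group trans to the angular methyl group.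

Step 23
Reactants: 30 (R)-but-3-yn-2-ol
Product: 31 (R)-tert-butyl(but-3-yn-2-yloxy)dimethylsilane
Conditions: t-BuMe2SiCl, imidazole, CH2Cl2, rt
Reagents that add atoms: tert-butylchlorodimethylsilane, CC(C)(C)[Si](C)(C)Cl
Why: Standard silylation protects the secondary alcohol of the commercial enantiopure alkynol without affecting its stereocentre.

Step 24
Reactants: 31 (R)-tert-butyl(but-3-yn-2-yloxy)dimethylsilane
Product: 32 (R,E)-tert-butyl[(4-iodobut-3-en-2-yl)oxy]dimethylsilane
Conditions: Cp2Zr(H)Cl, THF, rt; then I2, 0 °C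
Reagents that add atoms: iodine, II
Why: Hydrozirconation of the terminal alkyne is a syn addition that places zirconium on the terminal carbon, and iodinolysis with retention gives the (E)-vinyl iodide.

Step 25
Reactants: 29 1-[(1S,3aS,6aR)-5-Az-6a-methyl-1,2,3,3a,6,6a-hexahydropentalen-1-yl]ethan-1-one, 32 (R,E)-tert-butyl[(4-iodobut-3-en-2-yl)oxy]dimethylsilane
Product: 34 (2S,3E,5R)-2-[(1S,3aS,6aR)-5-Az-6a-methyl-1,2,3,3a,6,6a-hexahydropentalen-1-yl]-5-(tert-butyldimethylsilyloxy)hex-3-en-2-ol, via vinyllithium 33 (not isolated)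
Conditions: 32, t-BuLi (2 equiv), Et2O, −78 °C; CeCl3, THF, −78 °C; then 29, −78 °C
Reagents that add atoms: none
Why: Iodine–lithium exchange and transmetallation to cerium give a weakly basic vinyl nucleophile whose 1,2-addition to the methyl ketone should follow the Felkin–Anh model (attack anti to the quaternary-carbon branch of the adjacent stereocentre), which gives the required configuration of the tertiary carbinol.

Step 26
Reactants: 34 (2S,3E,5R)-2-[(1S,3aS,6aR)-5-Az-6a-methyl-1,2,3,3a,6,6a-hexahydropentalen-1-yl]-5-(tert-butyldimethylsilyloxy)hex-3-en-2-ol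
Product: 35 analogue of 34 with a free 4-hydroxyl on the azulene unit
Conditions: HF·pyridine, excess pyridine, THF, 0 °C
Reagents that add atoms: none
Why: Buffered fluoride cleaves the secondary triethylsilyl ether much faster than the two tert-butyldimethylsilyl ethers (selective desilylation), so only the ring-D carbinol is freed.

Step 27
Reactants: 35 analogue of 34 with a free 4-hydroxyl on the azulene unit
Product: 36 bis(tert-butyldimethylsilyl) ether of the target (ring-D ketone in place)
Conditions: Dess–Martin periodinane, NaHCO3, CH2Cl2, 0 °C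
Reagents that add atoms: none
Why: Dess–Martin oxidation under buffered, non-basic conditions oxidises the only free secondary alcohol to the ring-D ketone without enolising the allylic α-centre, the tertiary alcohol being inert.

Step 28
Reactants: 36 bis(tert-butyldimethylsilyl) ether of the target
Product: 37 CNP0358460.1
Conditions: HF·pyridine, THF, 0 °C to rt
Reagents that add atoms: none
Why: Global fluoride-mediated desilylation under mildly acidic, non-basic conditions releases the two secondary alcohols without β-elimination of the β-hydroxy ketone or ionisation of the tertiary allylic alcohol.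

Compound list
1 | tert-butyl 2-[(4R,6S)-6-formyl-2,2-dimethyl-1,3-dioxan-4-yl]acetate | O=C[C@@H]1C[C@H](CC(=O)OC(C)(C)C)OC(C)(C)O1 | starting material
2 | tert-butyl 2-[(4R,6S)-6-ethenyl-2,2-dimethyl-1,3-dioxan-4-yl]acetate | C=C[C@@H]1C[C@H](CC(=O)OC(C)(C)C)OC(C)(C)O1 | intermediate
3 | (4R,6S)-6-ethenyl-4-hydroxyoxan-2-one | C=C[C@@H]1C[C@@H](O)CC(=O)O1 | intermediate
4 | methyl 4-iodobutanoate | COC(=O)CCCI | starting material
5 | methyl 4-[(3S,4R,6S)-6-ethenyl-4-hydroxy-2-oxooxan-3-yl]butanoate (3,4-trans) | C=C[C@@H]1C[C@@H](O)[C@H](CCCC(=O)OC)C(=O)O1 | intermediate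
6 | methyl 4-[(3S,4R,6S)-6-ethenyl-2-oxo-4-(triethylsilyloxy)oxan-3-yl]butanoate | C=C[C@@H]1C[C@@H](O[Si](CC)(CC)CC)[C@H](CCCC(=O)OC)C(=O)O1 | intermediate
7 | methyl (3S)-3-[(1R,3S)-3-hydroxy-1-(triethylsilyloxy)pent-4-en-1-yl]-2-oxocyclopentane-1-carboxylate (C-1 epimers and enol form) | C=C[C@@H](O)C[C@@H](O[Si](CC)(CC)CC)[C@@H]1CCC(C(=O)OC)C1=O | intermediate
8 | methyl (3S)-3-[(1R,3S)-3-(tert-butyldimethylsilyloxy)-1-(triethylsilyloxy)pent-4-en-1-yl]-2-oxocyclopentane-1-carboxylate | C=C[C@@H](O[Si](C)(C)C(C)(C)C)C[C@@H](O[Si](CC)(CC)CC)[C@@H]1CCC(C(=O)OC)C1=O | intermediate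
9 | methyl (3S)-3-[(1R,3S)-3-(tert-butyldimethylsilyloxy)-1-(triethylsilyloxy)pent-4-en-1-yl]-2-(trifluoromethylsulfonyloxy)cyclopent-1-ene-1-carboxylate | C=C[C@@H](O[Si](C)(C)C(C)(C)C)C[C@@H](O[Si](CC)(CC)CC)[C@@H]1CCC(C(=O)OC)=C1OS(=O)(=O)C(F)(F)F | intermediate
10 | B-alkyl-9-borabicyclo[3.3.1]nonane from 9 (boron on the terminal carbon of the former vinyl group) | C1CCC2CCCC1B2CC[C@@H](O[Si](C)(C)C(C)(C)C)C[C@@H](O[Si](CC)(CC)CC)[C@@H]1CCC(C(=O)OC)=C1OS(=O)(=O)C(F)(F)F | intermediate
11 | methyl (3aR,4R,6R)-6-(tert-butyldimethylsilyloxy)-4-(triethylsilyloxy)-2,3,3a,4,5,6,7,8-octahydroazulene-1-carboxylate (3a-H, 4-O and 6-O on one face) | COC(=O)C1=C2CC[C@@H](O[Si](C)(C)C(C)(C)C)C[C@@H](O[Si](CC)(CC)CC)[C@@H]2CC1 | intermediate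
12 | lithium dienolate of 11 (ester enolate conjugated with the 8,8a-double bond) | [Li+].[O-]C(OC)=C1CC[C@H]2[C@H](O[Si](CC)(CC)CC)C[C@H](O[Si](C)(C)C(C)(C)C)CC=C12 | intermediate
13 | methyl (1S,3aR,4R,6R)-6-(tert-butyldimethylsilyloxy)-4-(triethylsilyloxy)-1,2,3,3a,4,5,6,7-octahydroazulene-1-carboxylate (1-H cis to 3a-H) | COC(=O)[C@H]1CC[C@H]2[C@H](O[Si](CC)(CC)CC)C[C@H](O[Si](C)(C)C(C)(C)C)CC=C12 | intermediate
14 | (1S,3aR,4R,6R)-6-(tert-butyldimethylsilyloxy)-4-(triethylsilyloxy)-1,2,3,3a,4,5,6,7-octahydroazulene-1-carbaldehyde | O=C[C@H]1CC[C@H]2[C@H](O[Si](CC)(CC)CC)C[C@H](O[Si](C)(C)C(C)(C)C)CC=C12 | intermediate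
15 | (1R,3aR,4R,6R)-6-(tert-butyldimethylsilyloxy)-1-ethynyl-4-(triethylsilyloxy)-1,2,3,3a,4,5,6,7-octahydroazulene (Az–C≡CH) | C#C[C@H]1CC[C@H]2[C@H](O[Si](CC)(CC)CC)C[C@H](O[Si](C)(C)C(C)(C)C)CC=C12 | intermediate
16 | 1-cyclobutylethan-1-one | CC(=O)C1CCC1 | starting material
17 | 1-(1-bromocyclobutyl)ethan-1-one | CC(=O)C1(Br)CCC1 | intermediate
18 | 1-(cyclobut-1-en-1-yl)ethan-1-one | CC(=O)C1=CCC1 | intermediate
19 | (1S)-1-(cyclobut-1-en-1-yl)ethan-1-ol | C[C@H](O)C1=CCC1 | intermediate
20 | (1S)-1-[(1S,4S)-5-oxabicyclo[2.1.0]pentan-1-yl]ethan-1-ol (erythro epoxy alcohol) | C[C@H](O)[C@@]12CC[C@@H]1O2 | intermediate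
21 | (Az-ethynyl)diethylalane | CC[Al](CC)C#C[C@H]1CC[C@H]2[C@H](O[Si](CC)(CC)CC)C[C@H](O[Si](C)(C)C(C)(C)C)CC=C12 | intermediate
22 | (1R,2S)-2-(Az-ethynyl)-1-[(1S)-1-hydroxyethyl]cyclobutan-1-ol (ring hydroxyl trans to the alkynyl group) | C[C@H](O)[C@@]1(O)CC[C@H]1C#C[C@H]2CC[C@H]3[C@H](O[Si](CC)(CC)CC)C[C@H](O[Si](C)(C)C(C)(C)C)CC=C23 | intermediate
23 | 1-[(1R,2S)-2-(Az-ethynyl)-1-hydroxycyclobutyl]ethan-1-one | CC(=O)[C@@]1(O)CC[C@H]1C#C[C@H]2CC[C@H]3[C@H](O[Si](CC)(CC)CC)C[C@H](O[Si](C)(C)C(C)(C)C)CC=C23 | intermediate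
24 | (1R,2S)-2-(Az-ethynyl)-1-(prop-1-en-2-yl)cyclobutan-1-ol (isopropenyl cis to alkynyl) | C=C(C)[C@@]1(O)CC[C@H]1C#C[C@H]2CC[C@H]3[C@H](O[Si](CC)(CC)CC)C[C@H](O[Si](C)(C)C(C)(C)C)CC=C23 | intermediate
25 | (3aS,6aR)-5-Az-6a-methyl-3,3a,6,6a-tetrahydropentalen-1(2H)-one (cis-fused) | O=C1CC[C@H]2C=C([C@H]3CC[C@H]4[C@H](O[Si](CC)(CC)CC)C[C@H](O[Si](C)(C)C(C)(C)C)CC=C34)C[C@]21C | intermediate
26 | (3aS,6aR)-5-Az-6a-methyl-3,3a,6,6a-tetrahydropentalen-1-yl trifluoromethanesulfonate | O=S(=O)(OC1=CC[C@H]2C=C([C@H]3CC[C@H]4[C@H](O[Si](CC)(CC)CC)C[C@H](O[Si](C)(C)C(C)(C)C)CC=C34)C[C@]21C)C(F)(F)F | intermediate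
27 | (3aS,6aR)-5-Az-1-(1-ethoxyethenyl)-6a-methyl-3,3a,6,6a-tetrahydropentalene | CCOC(=C)C1=CC[C@H]2C=C([C@H]3CC[C@H]4[C@H](O[Si](CC)(CC)CC)C[C@H](O[Si](C)(C)C(C)(C)C)CC=C34)C[C@]21C | intermediate
28 | 1-[(3aS,6aR)-5-Az-6a-methyl-3,3a,6,6a-tetrahydropentalen-1-yl]ethan-1-one | CC(=O)C1=CC[C@H]2C=C([C@H]3CC[C@H]4[C@H](O[Si](CC)(CC)CC)C[C@H](O[Si](C)(C)C(C)(C)C)CC=C34)C[C@]21C | intermediate
29 | 1-[(1S,3aS,6aR)-5-Az-6a-methyl-1,2,3,3a,6,6a-hexahydropentalen-1-yl]ethan-1-one (acetyl trans to the angular methyl) | CC(=O)[C@H]1CC[C@H]2C=C([C@H]3CC[C@H]4[C@H](O[Si](CC)(CC)CC)C[C@H](O[Si](C)(C)C(C)(C)C)CC=C34)C[C@]21C | intermediate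
30 | (R)-but-3-yn-2-ol | C[C@@H](O)C#C | starting material
31 | (R)-tert-butyl(but-3-yn-2-yloxy)dimethylsilane | C[C@@H](O[Si](C)(C)C(C)(C)C)C#C | intermediate
32 | (R,E)-tert-butyl[(4-iodobut-3-en-2-yl)oxy]dimethylsilane | C[C@@H](O[Si](C)(C)C(C)(C)C)/C=C/I | intermediate
33 | (R,E)-[3-(tert-butyldimethylsilyloxy)but-1-en-1-yl]lithium | C[C@@H](O[Si](C)(C)C(C)(C)C)/C=C/[Li] | intermediate
34 | (2S,3E,5R)-2-[(1S,3aS,6aR)-5-Az-6a-methyl-1,2,3,3a,6,6a-hexahydropentalen-1-yl]-5-(tert-butyldimethylsilyloxy)hex-3-en-2-ol | C[C@@H](O[Si](C)(C)C(C)(C)C)/C=C/[C@](C)(O)[C@H]1CC[C@H]2C=C([C@H]3CC[C@H]4[C@H](O[Si](CC)(CC)CC)C[C@H](O[Si](C)(C)C(C)(C)C)CC=C34)C[C@]21C | intermediate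
35 | analogue of 34 with a free 4-hydroxyl on the azulene unit (triethylsilyl group removed) | C[C@@H](O[Si](C)(C)C(C)(C)C)/C=C/[C@](C)(O)[C@H]1CC[C@H]2C=C([C@H]3CC[C@H]4[C@H](O)C[C@H](O[Si](C)(C)C(C)(C)C)CC=C34)C[C@]21C | intermediate
36 | bis(tert-butyldimethylsilyl) ether of the target (ring-D ketone, both secondary alcohols silylated) | C[C@@H](O[Si](C)(C)C(C)(C)C)/C=C/[C@](C)(O)[C@H]1CC[C@H]2C=C([C@H]3CC[C@H]4C(=O)C[C@H](O[Si](C)(C)C(C)(C)C)CC=C34)C[C@]21C | intermediate
37 | CNP0358460.1 | C[C@@H](O)/C=C/[C@](C)(O)[C@H]1CC[C@H]2C=C([C@H]3CC[C@H]4C(=O)C[C@H](O)CC=C34)C[C@]21C | target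

Total step count: 28. Longest linear sequence: 22 steps (steps 1–11, 16–22 and 25–28).

Steps most likely to fail

Step 19 (gold cascade). The unsubstituted cyclobutane CH2 may migrate in place of the alkynyl-bearing carbon, which would lead to a bridged ketone, or cyclisation at the hindered alkyne may be slow. The fallback sets out from 15 and comes back at 25: the same ring-fusion bond is made on an open-chain 3-silyloxy-1,5-enyne, in which only the ring carbon can migrate, and ring A is closed afterwards. Addition of the zinc acetylide of 15 to acrolein (Me2Zn, ProPhenol ligand of the required handedness) gives the propargylic alcohol F1, which is converted with MsCl and Et3N into the mesylate F2. Pd(OAc)2, PPh3 and Et2Zn turn F2 into the allenylzinc reagent, whose addition to methacrolein should give the anti homopropargylic alcohol F3. Silylation with Et3SiOTf and 2,6-lutidine gives the triethylsilyl ether F4. Ph3PAuCl and AgSbF6 with iPrOH then effect the cyclisation/pinacol shift to the cyclopentene carbaldehyde F5, with formyl and vinyl groups expected cis. Intramolecular alkene hydroacylation with [Rh(dppe)]ClO4 closes the cyclopentanone and gives 25.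

Step 8 (closure of ring D). Protodeboronation or β-hydride elimination of the alkylpalladium species may outrun closure of the seven-membered ring. The fallback sets out from 9 and comes back at 11. Stille coupling of 9 with tributyl(vinyl)stannane (Pd(PPh3)4, LiCl) gives the triene ester F6. Ring-closing metathesis of its two vinyl groups with the second-generation Grubbs catalyst gives the bicyclic dienoate F7. Hydrogenation of only the disubstituted ring-D alkene with RhCl(PPh3)3 and H2 then gives 11.

Step 3 (lactone alkylation). Proton transfer to the iodo ester and its self-condensation may compete with C-alkylation by an unactivated primary iodide. The fallback sets out from 3 and comes back at 5. The dianion of 3 is alkylated with the activated allylic halide methyl (E)-4-bromobut-2-enoate to give the enoate F8. Its conjugated double bond is then reduced chemoselectively with [(Ph3P)CuH]6, which gives 5.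

Further compounds
F1 | step 19 | 1-Az-pent-4-en-1-yn-3-ol (propargylic alcohol, single enantiomer as drawn) | C=C[C@@H](O)C#C[C@H]1CC[C@H]2[C@H](O[Si](CC)(CC)CC)C[C@H](O[Si](C)(C)C(C)(C)C)CC=C12
F2 | step 19 | methanesulfonate of F1 | C=C[C@@H](OS(C)(=O)=O)C#C[C@H]1CC[C@H]2[C@H](O[Si](CC)(CC)CC)C[C@H](O[Si](C)(C)C(C)(C)C)CC=C12
F3 | step 19 | anti-6-Az-4-ethenyl-2-methylhex-1-en-5-yn-3-ol | C=C(C)[C@@H](O)[C@@H](C=C)C#C[C@H]1CC[C@H]2[C@H](O[Si](CC)(CC)CC)C[C@H](O[Si](C)(C)C(C)(C)C)CC=C12
F4 | step 19 | triethylsilyl ether of F3 | C=C(C)[C@@H](O[Si](CC)(CC)CC)[C@@H](C=C)C#C[C@H]1CC[C@H]2[C@H](O[Si](CC)(CC)CC)C[C@H](O[Si](C)(C)C(C)(C)C)CC=C12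
F5 | step 19 | cis-4-Az-2-ethenyl-1-methylcyclopent-3-ene-1-carbaldehyde | C=C[C@H]1C=C([C@H]2CC[C@H]3[C@H](O[Si](CC)(CC)CC)C[C@H](O[Si](C)(C)C(C)(C)C)CC=C23)C[C@@]1(C)C=O
F6 | step 8 | methyl (3R)-2-ethenyl-3-[(1R,3S)-3-(tert-butyldimethylsilyloxy)-1-(triethylsilyloxy)pent-4-en-1-yl]cyclopent-1-ene-1-carboxylate | C=C[C@@H](O[Si](C)(C)C(C)(C)C)C[C@@H](O[Si](CC)(CC)CC)[C@@H]1CCC(C(=O)OC)=C1C=C
F7 | step 8 | methyl 6-(tert-butyldimethylsilyloxy)-4-(triethylsilyloxy)-2,3,3a,4,5,6-hexahydroazulene-1-carboxylate (configuration as in 11) | COC(=O)C1=C2C=C[C@@H](O[Si](C)(C)C(C)(C)C)C[C@@H](O[Si](CC)(CC)CC)[C@@H]2CC1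
F8 | step 3 | methyl (E)-4-[(3S,4R,6S)-6-ethenyl-4-hydroxy-2-oxooxan-3-yl]but-2-enoate | C=C[C@@H]1C[C@@H](O)[C@H](C/C=C/C(=O)OC)C(=O)O1
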